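## Retrosynthetic overview

1. Target ⇐ cis-epoxy alcohol 15 by trans-diaxial methanolysis; 15 ⇐ cyclohexenol 14 by OH-directed epoxidation, so C4′ and C5′ are relayed from C1′.
2. Dihydrofuran ring ⇐ aryl diazoacetate 10 by Rh(II)-catalysed diastereoselective carbene insertion into the ArO–CH2 C–H bond (C2–C3 bond, sets C2; C3 corrected to trans by epimerisation). This is the key step, chosen instead of an aldol/etherification or biomimetic 8–5′ coupling.
3. 10 ⇐ iodophenol 6 + spiro-epoxide 4 (phenoxide opening), then Pd coupling with ethyl diazoacetate.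
4. 4 ⇐ butadiene + 2-bromoacrolein by catalytic enantioselective Diels–Alder (sets C1′).
5. Ring order: arene (purchased) → cyclohexene (Diels–Alder) → dihydrofuran (C–H insertion) → cyclohexane oxygenation last.

Assumption: the catalyst antipodes in Steps 1 and 7 are assigned from my recollection of the usual sense of induction for these catalyst classes; if the first run shows the opposite sense, the mirror-image catalyst is used and nothing else changes.

## Route

**Step 1**
Reactants: 1 buta-1,3-diene; 2 2-bromoacrolein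
Product: 3 (R)-1-bromocyclohex-3-ene-1-carbaldehyde
Conditions: N-Ts-(S)-tryptophan-derived B-n-Bu oxazaborolidinone (10 mol %), CH2Cl2, −78 → −40 °C
Reagents that add atoms: none beyond the listed reactants
Why: Catalytic enantioselective Diels–Alder reaction (Corey oxazaborolidine); the catalyst shields one face of the s-cis α-bromoenal, so the quaternary carbon (future C1′) is formed as R, and endo/exo is irrelevant with butadiene.

**Step 2**
Reactants: 3
Product: 4 (S)-1-oxaspiro[2.5]oct-5-ene
Conditions: NaBH4, EtOH, 0 °C; then aq. KOH, 0 °C → rt (one pot); pentane extraction (volatile)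
Reagents that add atoms: none
Why: Aldehyde reduction to the bromohydrin, then Williamson-type 3-exo-tet epoxide closure; the intramolecular SN2 inverts the C–Br carbon, converting (R)-C–Br into (S)-C–O.

**Step 3**
Reactants: 5 ethyl 3-(4-hydroxy-3-methoxyphenyl)propanoate
Product: 6 ethyl 3-(4-hydroxy-3-iodo-5-methoxyphenyl)propanoate
Conditions: I2, NaHCO3, THF/H2O, 0 °C → rt
Reagents that add atoms: iodine, II
Why: Electrophilic aromatic iodination of the phenoxide, which directs to the only free ortho position (para is blocked).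

**Step 4**
Reactants: 6; 4
Product: 7 ethyl 3-(4-{[(1S)-1-hydroxycyclohex-3-en-1-yl]methoxy}-3-iodo-5-methoxyphenyl)propanoate
Conditions: Cs2CO3, DMF, 80 °C, sealed tube
Reagents that add atoms: none beyond the listed reactants
Why: SN2 opening of the 2,2-disubstituted epoxide by phenoxide at the unhindered CH2 terminus; C1′ is not touched and emerges as the free tertiary alcohol.

**Step 5**
Reactants: 7
Product: 8 ethyl 3-[3-iodo-5-methoxy-4-({(1S)-1-[(triethylsilyl)oxy]cyclohex-3-en-1-yl}methoxy)phenyl]propanoate
Conditions: TESOTf, 2,6-lutidine, CH2Cl2, −78 → 0 °C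
Reagents that add atoms: triethylsilyl triflate, CC[Si](CC)(CC)OS(=O)(=O)C(F)(F)F
Why: Silylation of the tertiary alcohol, which would otherwise undergo carbene O–H insertion in Step 7 and trap the cis ester as a γ-lactone in Step 8.

**Step 6**
Reactants: 8; 9 ethyl diazoacetate
Product: 10 ethyl 3-[3-(1-diazo-2-ethoxy-2-oxoethyl)-5-methoxy-4-({(1S)-1-[(triethylsilyl)oxy]cyclohex-3-en-1-yl}methoxy)phenyl]propanoate
Conditions: Pd(PPh3)4 (5 mol %), Ag2CO3, Et3N, toluene, rt
Reagents that add atoms: none beyond the listed reactants (9, CCOC(=O)C=[N+]=[N-])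
Why: Pd-catalysed cross-coupling (C–H arylation) of an acceptor diazo ester with an aryl iodide at room temperature, which keeps the diazo group and gives the donor/acceptor carbene precursor in one step.

**Step 7**
Reactants: 10
Product: 11 ethyl (2S,3R)-5-(3-ethoxy-3-oxopropyl)-7-methoxy-2-{(1S)-1-[(triethylsilyl)oxy]cyclohex-3-en-1-yl}-2,3-dihydro-1-benzofuran-3-carboxylate (2,3-cis)
Conditions: Rh2(R-PTTL)4 (2 mol %), toluene, −40 → 0 °C
Reagents that add atoms: none (N2 lost)
Why: Rh(II) donor/acceptor-carbene intramolecular 1,5 C–H insertion into the ether-activated OCH2; the chiral carboxylate catalyst selects one diastereotopic hydrogen and so sets C2 as S (the nearly pseudo-symmetric C1′ exerts little bias), with the kinetic cis ester at C3.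

**Step 8**
Reactants: 11
Product: 12 ethyl (2S,3S)-5-(3-ethoxy-3-oxopropyl)-7-methoxy-2-{(1S)-1-[(triethylsilyl)oxy]cyclohex-3-en-1-yl}-2,3-dihydro-1-benzofuran-3-carboxylate (2,3-trans)
Conditions: NaOEt (0.3 equiv), EtOH, 0 °C → rt
Reagents that add atoms: none (ethoxide/ethyl ester exchange is degenerate)
Why: Base-mediated epimerisation of the benzylic α-ester centre via the enolate to the thermodynamically preferred trans isomer, placing the ester anti to the bulky C2 substituent; C2 is not enolisable and is retained.

**Step 9**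
Reactants: 12
Product: 13 3-[(2S,3R)-3-(hydroxymethyl)-7-methoxy-2-{(1S)-1-[(triethylsilyl)oxy]cyclohex-3-en-1-yl}-2,3-dihydro-1-benzofuran-5-yl]propan-1-ol
Conditions: LiAlH4, THF, 0 °C
Reagents that add atoms: none
Why: Hydride reduction of both ethyl esters gives the C3 hydroxymethyl and the 3-hydroxypropyl chain in one operation; C3 changes from S to R only through CIP priority.

**Step 10**
Reactants: 13
Product: 14 (1S)-1-[(2S,3R)-3-(hydroxymethyl)-5-(3-hydroxypropyl)-7-methoxy-2,3-dihydro-1-benzofuran-2-yl]cyclohex-3-en-1-ol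
Conditions: TBAF, THF, rt → 40 °C
Reagents that add atoms: none
Why: Fluoride-mediated desilylation frees the tertiary homoallylic alcohol needed to direct the next step.

**Step 11**
Reactants: 14
Product: 15 (1S,3S,6R)-3-[(2S,3R)-3-(hydroxymethyl)-5-(3-hydroxypropyl)-7-methoxy-2,3-dihydro-1-benzofuran-2-yl]-7-oxabicyclo[4.1.0]heptan-3-ol (epoxide syn to the tertiary OH)
Conditions: VO(acac)2 (5 mol %), t-BuOOH (decane, 1.5 equiv), CH2Cl2, 0 °C → rt
Reagents that add atoms: tert-butyl hydroperoxide, CC(C)(C)OO
Why: Hydroxyl-directed vanadium-catalysed epoxidation of a cyclic homoallylic alcohol; the vanadate ester of the axial C1′–OH delivers oxygen to the syn face, fixing the future C5′–O bond cis to the C1′–OH.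

**Step 12**
Reactants: 15
Product: 16 (1S,3S,4S)-1-[(2S,3R)-3-(hydroxymethyl)-5-(3-hydroxypropyl)-7-methoxy-2,3-dihydro-1-benzofuran-2-yl]-4-methoxycyclohexane-1,3-diol
Conditions: CSA (10 mol %), MeOH, 0 °C → rt
Reagents that add atoms: methanol, CO
Why: Acid-catalysed trans-diaxial epoxide opening (Fürst–Plattner): from the half-chair with the large C1′ substituent equatorial and OH axial, methanol attacks C4′ (also the carbon more remote from the electron-withdrawing C1′–O) with inversion, giving 4-OMe trans to 3-OH; the syn tertiary OH cannot attack from the backside.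

## Compound list

1 | buta-1,3-diene | C=CC=C | starting material
2 | 2-bromoacrolein (2-bromoprop-2-enal) | C=C(Br)C=O | starting material
3 | (R)-1-bromocyclohex-3-ene-1-carbaldehyde | O=C[C@@]1(Br)CCC=CC1 | intermediate
4 | (S)-1-oxaspiro[2.5]oct-5-ene | O1C[C@@]12CCC=CC2 | intermediate
5 | ethyl 3-(4-hydroxy-3-methoxyphenyl)propanoate (ethyl dihydroferulate) | CCOC(=O)CCc1ccc(O)c(OC)c1 | starting material
6 | ethyl 3-(4-hydroxy-3-iodo-5-methoxyphenyl)propanoate | CCOC(=O)CCc1cc(I)c(O)c(OC)c1 | intermediate
7 | ethyl 3-(4-{[(1S)-1-hydroxycyclohex-3-en-1-yl]methoxy}-3-iodo-5-methoxyphenyl)propanoate | CCOC(=O)CCc1cc(I)c(OC[C@]2(O)CCC=CC2)c(OC)c1 | intermediate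
8 | TES ether of 7 | CCOC(=O)CCc1cc(I)c(OC[C@]2(O[Si](CC)(CC)CC)CCC=CC2)c(OC)c1 | intermediate
9 | ethyl diazoacetate | CCOC(=O)C=[N+]=[N-] | starting material
10 | aryl diazoacetate (ethyl 2-aryl-2-diazoacetate of 8) | CCOC(=O)CCc1cc(C(=[N+]=[N-])C(=O)OCC)c(OC[C@]2(O[Si](CC)(CC)CC)CCC=CC2)c(OC)c1 | intermediate
11 | (2S,3R)-cis-dihydrobenzofuran diester, 1′S TES ether | COc1cc(CCC(=O)OCC)cc2c1O[C@H]([C@]1(O[Si](CC)(CC)CC)CCC=CC1)[C@@H]2C(=O)OCC | intermediate
12 | (2S,3S)-trans-dihydrobenzofuran diester, 1′S TES ether | COc1cc(CCC(=O)OCC)cc2c1O[C@H]([C@]1(O[Si](CC)(CC)CC)CCC=CC1)[C@H]2C(=O)OCC | intermediate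
13 | (2S,3R)-trans diol, 1′S TES ether | COc1cc(CCCO)cc2c1O[C@H]([C@]1(O[Si](CC)(CC)CC)CCC=CC1)[C@H]2CO | intermediate
14 | (1S)-1-[(2S,3R)-3-(hydroxymethyl)-5-(3-hydroxypropyl)-7-methoxy-2,3-dihydrobenzofuran-2-yl]cyclohex-3-en-1-ol | COc1cc(CCCO)cc2c1O[C@H]([C@]1(O)CCC=CC1)[C@H]2CO | intermediate
15 | (1S,3S,6R)-3-[that dihydrobenzofuran-2-yl]-7-oxabicyclo[4.1.0]heptan-3-ol (cis-epoxy alcohol) | COc1cc(CCCO)cc2c1O[C@H]([C@]1(O)CC[C@H]3O[C@H]3C1)[C@H]2CO | intermediate
16 | (1S,3S,4S)-1-[(2S,3R)-3-(hydroxymethyl)-5-(3-hydroxypropyl)-7-methoxy-2,3-dihydro-1-benzofuran-2-yl]-4-methoxycyclohexane-1,3-diol | COc1cc(CCCO)cc2c1O[C@H]([C@]1(O)CC[C@H](OC)[C@@H](O)C1)[C@H]2CO | target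

## Summary

Total steps: 12. Longest linear sequence: 11 (Steps 1, 2, 4–12). Step 3 is the single step of the other branch.

Steps most likely to fail:

1. **Step 7 (carbene C–H insertion).** The OCH2 is next to a quaternary, silyloxy-bearing carbon, so insertion may be slow, and C2 selectivity rests on the catalyst alone. The C2 epimers are near-pseudo-enantiomers and are realistically separable only after Step 12. Fallback: drop the insertion and form C2–C3 by an auxiliary-controlled anti-aldol between an (o-haloaryl)acetyl imide and (S)-1-(silyloxy)cyclohex-3-ene-1-carbaldehyde, then close O1–C7a by Cu-catalysed intramolecular O-arylation.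
2. **Step 6 (Pd coupling of the ortho-alkoxy, electron-rich aryl iodide with ethyl diazoacetate).** Hindered, electron-rich iodides are poor substrates. Fallback: build the arylacetate first by Pd-catalysed α-arylation with the Reformatsky reagent BrZnCH2CO2Et, then install the diazo group by Regitz diazo transfer (p-ABSA, DBU).
3. **Step 12 (regioselectivity of epoxide methanolysis on the unprotected triol).** Attack at C5′ would give the regioisomeric methyl ether. Fallback: fix the C4′–OMe position at the Diels–Alder stage by using 2-methoxybutadiene (para-selective adduct) and the oxazaborolidinone antipode that gives the required C1′ configuration with this diene, then set the trans C4′-OMe/C5′-OH pair by hydroxyl-directed hydroboration–oxidation of the resulting enol ether.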